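**Strategy.** The tetrahydrofuran ring (O1, C2 bearing the aryl group, C3 bearing CH2OH, C4 bearing the arylcarbinol, C5H2) is cut at C2–C3 and C4–C5. The C5–O1–C2 unit is a nonstabilised carbonyl ylide (vanillin-derived ArCH=O(+)–CH2(−)). C3=C4 is the double bond of an (S)-γ-aryl butenolide whose lactone ties the future CH2OH carbon to the carbinol oxygen, which exploits the cis relationship of the C3 and C4 side chains. One (3+2) cycloaddition anti to the γ-aryl group makes both C–C bonds, the ring and three stereocentres under control of the single butenolide stereocentre. Hydride then opens the lactone and frees both phenols.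

Key step: step 5

Remark 1: ring atoms of the target are numbered O1, C2 (aryl), C3 (CH2OH), C4 (arylcarbinol), C5 (CH2); Ar = 3-methoxy-4-(pivaloyloxy)phenyl.
Remark 2: (S,S)-ProPhenol is assumed to deliver the alkynyl group to the Si face of the aryl aldehyde; if the sense proves opposite, (R,R)-ProPhenol is used and nothing else changes.

**Step 1**
Reactants: 1 vanillin; 2 pivaloyl chloride
Product: 3 4-formyl-2-methoxyphenyl pivalate
Conditions: Et3N, DMAP (cat.), CH2Cl2, 0 °C to rt
Reagents that add atoms: pivaloyl chloride (2), CC(C)(C)C(=O)Cl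
Why: DMAP-catalysed O-acylation of the phenol; the hindered aryl ester should survive the organozinc, acid chloride and fluoride steps and is removed by the final hydride reduction.

**Step 2**
Reactants: 3 4-formyl-2-methoxyphenyl pivalate; 4 methyl propiolate
Product: 5 methyl (R)-4-hydroxy-4-[3-methoxy-4-(pivaloyloxy)phenyl]but-2-ynoate
Conditions: Me2Zn (3 equiv), (S,S)-ProPhenol (10 mol %), Ph3P=O (20 mol %), toluene, 4 °C; aq. NH4Cl quench
Reagents that add atoms: methyl propiolate (4), C#CC(=O)OC
Why: Zinc–ProPhenol catalysed enantioselective alkynylation of an aryl aldehyde (Trost alkynylation), in which the dinuclear zinc complex binds the aldehyde and the alkynylzinc and delivers the alkynyl group to the Si face, setting the carbinol centre (R here because alkynyl outranks aryl; the same arrangement is S in the lactone and in the target).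

**Step 3**
Reactants: 5 methyl (R)-4-hydroxy-4-[3-methoxy-4-(pivaloyloxy)phenyl]but-2-ynoate
Product: 7 (S)-5-[3-methoxy-4-(pivaloyloxy)phenyl]furan-2(5H)-one, via Z-hydroxy enoate 6 (not isolated)
Conditions: H2 (1 atm), Pd/CaCO3 poisoned with Pb(OAc)2, quinoline, EtOAc, rt; then PPTS (cat.), CH2Cl2, rt
Reagents that add atoms: none
Why: Lindlar semi-hydrogenation gives the Z-enoate by syn addition of hydrogen, and the Z-γ-hydroxy ester lactonises under mild acid (intramolecular transesterification) without touching the carbinol centre.

**Step 4**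
Reactants: 3 4-formyl-2-methoxyphenyl pivalate; 8 (trimethylsilyl)methanol
Product: 9 4-{bis[(trimethylsilyl)methoxy]methyl}-2-methoxyphenyl pivalate
Conditions: Me3SiCH2OH (2.5 equiv), TsOH·H2O (cat.), benzene, reflux, Dean–Stark
Reagents that add atoms: (trimethylsilyl)methanol (8), C[Si](C)(C)CO
Why: Acid-catalysed acetalisation driven by azeotropic removal of water; it installs the silylmethyl group that later serves as the latent carbanion of the ylide.

**Step 5**
Reactants: 9 4-{bis[(trimethylsilyl)methoxy]methyl}-2-methoxyphenyl pivalate; 7 (S)-5-[3-methoxy-4-(pivaloyloxy)phenyl]furan-2(5H)-one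
Product: 12 (3S,3aR,6S,6aS)-3,6-bis[3-methoxy-4-(pivaloyloxy)phenyl]tetrahydro-1H,3H-furo[3,4-c]furan-1-one (cis-fused lactone; both aryl groups exo), via chloro ether 10 (not isolated), via carbonyl ylide 11 (not isolated)
Conditions: 9 (2 equiv), AcCl (2.2 equiv), SOCl2 (5 mol %), CH2Cl2, rt, then evaporation; crude 10 added slowly to 7 and anhydrous CsF (4 equiv), MeCN, 0 °C to rt
Reagents that add atoms: none
Why: AcCl turns acetal 9 into α-chloro ether 10, fluoride attack at silicon with loss of chloride (1,3-elimination) releases carbonyl ylide 11, and 11 adds across C3=C4 of butenolide 7 in a concerted but asynchronous suprafacial 1,3-dipolar (3+2) cycloaddition. The closest known reaction type is the silicon-based 1,3-elimination route to nonstabilised carbonyl ylides and their cycloaddition to α,β-unsaturated esters. The tetrahydrofuran ring closes by an intermolecular [4π+2π] union in which C5–C4 and C2–C3 form on one face of the lactone alkene, so the bicycle is necessarily cis-fused (in the stepwise limit: Michael addition of the CH2 terminus, then capture of the benzylic oxocarbenium ion by the enolate). C3 and C4 are set by approach anti to the γ-aryl group of 7, whose single stereocentre therefore fixes the absolute sense, and C2 by an exo transition state of the E-ylide that leaves its aryl group on the convex face, trans to the lactone carbonyl. The step needs regioselectivity, which the polarised ylide should supply (larger HOMO coefficient on the unsubstituted CH2 terminus, which bonds to the β-carbon, while the benzylic carbon goes to the α-carbon), facial and exo selectivity as above, and survival of the base-sensitive γ-stereocentre of 7, for which sparingly soluble CsF, low temperature and slow addition of 10 are chosen.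

**Step 6**
Reactants: 12 (3S,3aR,6S,6aS)-3,6-bis[3-methoxy-4-(pivaloyloxy)phenyl]tetrahydro-1H,3H-furo[3,4-c]furan-1-one
Product: 13 target
Conditions: LiAlH4 (excess), THF, 0 °C to rt; EtOAc quench, aq. potassium sodium tartrate
Reagents that add atoms: none
Why: Hydride reduction of the lactone to the 1,4-diol with concurrent reductive cleavage of both aryl pivalates; no stereocentre is touched, the lactone carbonyl becoming the CH2OH group and the lactone oxygen the benzylic hydroxyl.

**Compound list**
1 | vanillin (4-hydroxy-3-methoxybenzaldehyde) | COc1cc(C=O)ccc1O | starting material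
2 | pivaloyl chloride | CC(C)(C)C(=O)Cl | starting material
3 | 4-formyl-2-methoxyphenyl pivalate | COc1cc(C=O)ccc1OC(=O)C(C)(C)C | intermediate
4 | methyl propiolate | C#CC(=O)OC | starting material
5 | methyl (R)-4-hydroxy-4-[3-methoxy-4-(pivaloyloxy)phenyl]but-2-ynoate | COc1cc([C@@H](O)C#CC(=O)OC)ccc1OC(=O)C(C)(C)C | intermediate
6 | methyl (2Z,4S)-4-hydroxy-4-[3-methoxy-4-(pivaloyloxy)phenyl]but-2-enoate (not isolated) | COc1cc([C@@H](O)/C=C\C(=O)OC)ccc1OC(=O)C(C)(C)C | intermediate
7 | (S)-5-[3-methoxy-4-(pivaloyloxy)phenyl]furan-2(5H)-one | COc1cc([C@H]2OC(=O)C=C2)ccc1OC(=O)C(C)(C)C | intermediate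
8 | (trimethylsilyl)methanol | C[Si](C)(C)CO | starting material
9 | 4-{bis[(trimethylsilyl)methoxy]methyl}-2-methoxyphenyl pivalate | COc1cc(C(OC[Si](C)(C)C)OC[Si](C)(C)C)ccc1OC(=O)C(C)(C)C | intermediate
10 | 4-{chloro[(trimethylsilyl)methoxy]methyl}-2-methoxyphenyl pivalate (racemic, not isolated) | COc1cc(C(Cl)OC[Si](C)(C)C)ccc1OC(=O)C(C)(C)C | intermediate
11 | carbonyl ylide ArCH=O(+)–CH2(−), Ar = 3-methoxy-4-(pivaloyloxy)phenyl (not isolated) | COc1cc(C=[O+][CH2-])ccc1OC(=O)C(C)(C)C | intermediate
12 | (3S,3aR,6S,6aS)-3,6-bis[3-methoxy-4-(pivaloyloxy)phenyl]tetrahydro-1H,3H-furo[3,4-c]furan-1-one | COc1cc([C@@H](O4)[C@H]2CO[C@H](c3ccc(OC(=O)C(C)(C)C)c(OC)c3)[C@H]2C4=O)ccc1OC(=O)C(C)(C)C | intermediate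
13 | 4-[(2S,3R,4R)-4-[(S)-hydroxy(4-hydroxy-3-methoxyphenyl)methyl]-3-(hydroxymethyl)oxolan-2-yl]-2-methoxyphenol | COc1cc([C@@H](O)[C@H]2CO[C@H](c3ccc(O)c(OC)c3)[C@H]2CO)ccc1O | target

**Step count.** Total: 6 steps. Longest linear sequence: 5 steps (steps 1, 2, 3, 5, 6); step 4 is a one-step branch from 3.

**Steps most likely to fail**

Step 5. Fluoride may act as a base on the acidic γ-hydrogen of the butenolide, which would erode enantiopurity and feed dienolate side reactions. The ylide may also add with poor regio- or exo/endo control, or collapse to the epoxide before it is trapped. The fallback builds the same ring stepwise and sets out from butenolide 7, using chloro ether 10 made from 9 as in step 5. Benzophenone-sensitised photoaddition of methanol to 7 (MeOH, hν 350 nm; the hydroxymethyl radical adds to the β-carbon anti to the γ-aryl group) should give (4R,5S)-4-(hydroxymethyl)-5-[3-methoxy-4-(pivaloyloxy)phenyl]dihydrofuran-2(3H)-one F1. O-Alkylation of F1 with 10 (iPr2NEt, CH2Cl2, 0 °C) should give the mixed (trimethylsilyl)methyl acetal F2. LiN(SiMe3)2 and Me3SiCl (THF, −78 °C) should convert F2 into the silyl ketene acetal F3. Me3SiOTf (CH2Cl2, −78 °C) then ionises the acetal and the ketene acetal closes onto the tethered oxocarbenium ion (intramolecular Mukaiyama-type aldol with an acetal). The tether enforces the cis ring fusion and the aryl group takes the convex face, which returns the route to 12.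

Step 2. The enantioface selectivity of the alkynylation may be low, or of the opposite sense, with this acyloxy-substituted aryl aldehyde. The fallback sets out from 3: lithium methyl propiolate (LiN(SiMe3)2, methyl propiolate, THF, −78 °C) should give the racemic methyl 4-hydroxy-4-[3-methoxy-4-(pivaloyloxy)phenyl]but-2-ynoate F4. Lipase kinetic resolution (an immobilised lipase chosen by screening to leave the (R)-alcohol, vinyl acetate, MTBE, rt) is expected to acetylate the unwanted antipode to methyl (S)-4-acetoxy-4-[3-methoxy-4-(pivaloyloxy)phenyl]but-2-ynoate F5. The unreacted alcohol is 5, where the route is rejoined, at the cost of at most half of the material by design.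

Step 6. Once the pivalates are cleaved in the presence of hydride, the para-phenoxides may expel the benzylic oxygen functions through quinone methide formation, with reductive loss of benzylic oxygen or ring opening. The fallback sets out from 12 and separates the two events. LiBH4 (THF, 0 °C) should reduce only the lactone and give the diol 4-[(2S,3R,4R)-4-{(S)-hydroxy[3-methoxy-4-(pivaloyloxy)phenyl]methyl}-3-(hydroxymethyl)oxolan-2-yl]-2-methoxyphenyl pivalate F6. Methanolysis of the two aryl esters without hydride (K2CO3, MeOH, rt) then returns the route to 13.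

**Further compounds**
F1 | step 5 | (4R,5S)-4-(hydroxymethyl)-5-[3-methoxy-4-(pivaloyloxy)phenyl]dihydrofuran-2(3H)-one | COc1cc([C@@H](O2)[C@@H](CO)CC2=O)ccc1OC(=O)C(C)(C)C
F2 | step 5 | mixed acetal of F1 with the aryl aldehyde and (trimethylsilyl)methanol (acetal epimers) | COc1cc([C@@H](O2)[C@@H](COC(OC[Si](C)(C)C)c3ccc(OC(=O)C(C)(C)C)c(OC)c3)CC2=O)ccc1OC(=O)C(C)(C)C
F3 | step 5 | trimethylsilyl ketene acetal of F2 | COc1cc([C@@H](O2)[C@@H](COC(OC[Si](C)(C)C)c3ccc(OC(=O)C(C)(C)C)c(OC)c3)C=C2O[Si](C)(C)C)ccc1OC(=O)C(C)(C)C
F4 | step 2 | racemic methyl 4-hydroxy-4-[3-methoxy-4-(pivaloyloxy)phenyl]but-2-ynoate | COc1cc(C(O)C#CC(=O)OC)ccc1OC(=O)C(C)(C)C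
F5 | step 2 | methyl (S)-4-acetoxy-4-[3-methoxy-4-(pivaloyloxy)phenyl]but-2-ynoate | COc1cc([C@H](OC(C)=O)C#CC(=O)OC)ccc1OC(=O)C(C)(C)C
F6 | step 6 | 4-[(2S,3R,4R)-4-{(S)-hydroxy[3-methoxy-4-(pivaloyloxy)phenyl]methyl}-3-(hydroxymethyl)oxolan-2-yl]-2-methoxyphenyl pivalate | COc1cc([C@@H](O)[C@H]2CO[C@H](c3ccc(OC(=O)C(C)(C)C)c(OC)c3)[C@H]2CO)ccc1OC(=O)C(C)(C)C
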